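## The problem

Atoms are labelled along the skeleton: C3 is the ester carbonyl, C4 the ester-bearing CH, C5 its CH2 neighbour, C6 the quaternary carbon common to three rings, C7 the lactam carbonyl, N8, C9, C10 and C11 the N–CH2–CH–CH2 bridge, C12–C17 the enone ring (C14 carbinol, C17 ketone), C18 the second quaternary carbon, C19 its CH2OAc, and C20–C24 the keto chain back to N8 (C22 ketone, C23 methyl-bearing CH). Cyclopentane A (C4, C5, C6, C13, C14) and cyclohexenone B are fused at C13–C14. Ring C (C6, C13, C12, C11, C10, C18) and δ-lactam D (C6, C7, N8, C9, C10, C18) form a bicyclo[3.3.1] unit around the one-carbon bridge C18, and the nine-membered keto-lactam E spans N8 and C18. The crux is the vicinal pair of quaternary centres C6/C18. C10 is then dictated by the bridge, C14 can be set from C4, C4 is epimerisable and can be set late, and the remote C23 can only come from the chiral pool. The β-hydroxy ester (C14–OH next to the C4 ester: retro-aldol, dehydration), the acetate, the enone and the C23 methine α to the C22 ketone will not survive strong base or acid, so the end game must be neutral. Ring B is a 4-hydroxy-4-alkylcyclohex-2-enone, the dihydro para-quinol of a phenol with OH at C17 whose three contiguous carbons C12, C13 and C14 carry C11, C6 and C4. Such a phenol, with ring A closed from C14 to C13 through the three-atom tether C4–C5–C6, is what a cyclobutenone-derived vinylketene delivers on adding to a tethered alkyne.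

## Retrosynthesis

Target 44 is traced to alcohol 43, dienone 42 and phenol 41 by three redox changes. The only skeletal cut is the C14–O bond, made by oxidative addition of water para to the phenol OH of 41. This is preferred to carrying the tertiary alcohol through the synthesis because the β-hydroxy ester then appears only under neutral conditions, and the adjacent C4 ester directs the face.

Ring E of 41 is cut at C20=C21 (ring-closing metathesis of diene 40). Lactamisation or N-alkylation to a nine-membered ring would have no pre-organisation, whereas the two vinyl groups of 40 are held over ring D. The forward reaction must close a medium ring from a neopentyl vinyl group.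

Ring C and the lactam CH2 of 40/39/38 are cut together at C10–C11 and C9–H, back to hydroxylactam 36 and spiro-glutarimide phenol 35. An enamide at C9=C10 and an ortho-hydroxybenzyl cation at C11 are generated by the same acid, so no strong base, phenol protection or benzylic halide is needed and the second imide carbonyl is removed in the same operation. C10 can only form with C11 syn to the aryl bridge. C4 is equilibrated once the tetracycle is rigid (38 to 39).

Phenol 35 is cut at C13–C14 and C12–C17 to cyclobutenone 30, the key disconnection. It removes rings A and B at once and leaves a monocyclic glutarimide with an alkyne and a side chain. The forward step must make an unactivated alkyne capture the ketene; the three-atom tether is relied on for that.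

Cyclobutenone 30 comes from ethoxycyclobutanone 29 by loss of ethanol, and 29 from succinic half-ester 26 through its aldoketene and ethyl vinyl ether. This places the substituent on the enone α-carbon, which cyclobutenone syntheses from alkynes do not.

The propargylic ether of 26/25 is cut to formaldehyde and terminal alkyne 23. The alkyne carbon C12 comes from Me3SiCHN2 and C13 is the carbonyl carbon of the γ-lactone in lactol 21 and lactone 20. The lactone ties C13 to the C19 oxygen, so the alkyne must end cis to CH2OAc; an electrophilic alkynylation of a monocyclic imide would have to tell vinyl from CH2OR.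

Diester 20 is cut at C5–C6 to the cis-fused lactone imide 18 and dimethyl itaconate 19. Alkylation at the ring-fusion carbon of a 5/6 bicycle can only give the cis-fused product, which fixes C6 relative to C18 without any facial bias being needed.

Imide 18 is cut at its two N–C(=O) bonds to acid 16 (through amide 17) and amine 6; 6 comes from methyl (R)-3-hydroxy-2-methylpropanoate 1 through azides 2, 4 and 5 and carries C23.

Lactone 16 (from ester 15) is cut at C6–C18 to allylic chloride 14. The intramolecular palladium-catalysed allylic alkylation creates the quaternary centre C18 together with its vinyl group, which a conjugate addition to a dienoate could not do regioselectively. 14 is assembled from alcohol 12 and methyl malonyl chloride 13, and 12 from phosphonate 9 and chloroacetaldehyde 10 through diester 11; 9 comes from triethyl phosphonoacetate 7 and tert-butyl bromoacetate 8.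

## Roads not taken

Alternative 1: The cut is the C4–C14 bond of ring A. A six-membered α-diazo ketone A4, already holding rings B to E and the silylated C14 carbinol, would be irradiated in methanol; the carbinol carbon migrates to the carbene carbon and methanol traps the ketene to give A1, one desilylation from the target. Its merits are real: the migration is stereoretentive, C14 is set before any dearomatisation, and the end game is shorter than the present one. Its weak points lie before the key step. A4 is as complex as the target, with a larger ring A, and its route must still build the B/C/D/E core and place a diazo group regioselectively beside a tertiary silyl ether. C4 would be set by kinetic protonation next to a β-leaving group. The enone of ring B competes for light. The chosen plan has the less certain end game, but it builds rings A and B from an acyclic tether in one step with C11, C6 and C4 regiodefined.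

Alternative 2: The cut is the C20–C21 bond with simultaneous formation of quaternary C18. The potassium alkoxide of indolizidinone carbinol A5 would undergo an anionic oxy-Cope rearrangement to the bridged enamide keto-lactam A2, forming ring E by ring expansion. For ring E this is better than metathesis: no entropic penalty, no hindered alkene pair, and chirality transfer through a cyclic transition state. Against it, A2 holds only rings D and E: C6 is a spiro-cyclopentene with no configuration, and rings A to C, C10, C4 and C14 are still to come. The basic conditions also put the new C23 methine α to the forming ketone at risk. The chosen plan sets against the better ring E closure a convergent A/B/C assembly with C6/C18 locked by a lactone, and a fallback for the metathesis.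

Alternative 3: The cut is the C22–C23 bond. Irradiation of the seven-membered N-propyl imide A6 at 254 nm would give, by γ-hydrogen abstraction, azetidinol closure and C–N cleavage, the nine-membered keto-lactam A3. It makes ring E and its ketone from a plain propyl group and needs neither a chiral amine nor metathesis, which is more economical than the present ring E sequence. Its weak points are that C23 is formed from a biradical with no control element, the choice between the two imide carbonyls and the fragmentation pathway are uncertain, and A3 still lacks rings A, B and D. The chosen plan takes C23 from the chiral pool at the cost of a four-step amine synthesis.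

Key step: step 21

Remark: the side-chain carbinol carbon C22 (steps 2 to 28) and the ester-bearing carbon C4 (steps 13 to 23) are carried as mixtures of both epimers, because C22 is oxidised in step 29 and C4 is equilibrated in step 24; the SMILES leave these centres open.

Remark: the sense of induction in step 9 is assumed for the (S,S)-ligand; if a trial gives the antipode, the (R,R)-ligand is used.

Step 1
Reactants: 1 methyl (R)-3-hydroxy-2-methylpropanoate
Product: 2 methyl (R)-3-azido-2-methylpropanoate
Conditions: PPh3, DIAD, (PhO)2P(O)N3, THF, 0 °C to rt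
Reagents that add atoms: diphenylphosphoryl azide, [N-]=[N+]=NP(=O)(Oc1ccccc1)Oc1ccccc1
Why: Mitsunobu azidation of the primary alcohol; the stereocentre is not the reacting carbon, so the configuration of 1 is kept.

Step 2
Reactants: 2 methyl (R)-3-azido-2-methylpropanoate
Product: 4 (4R)-5-azido-4-methylpent-1-en-3-ol (both C3 epimers), via azido aldehyde 3 (not isolated)
Conditions: i-Bu2AlH, CH2Cl2, −78 °C; then CH2=CHMgBr, THF, −78 to 0 °C
Reagents that add atoms: vinylmagnesium bromide, C=C[Mg]Br
Why: Half-reduction to the aluminium hemiacetal and Grignard addition in the same flask avoid isolating the epimerisable α-methyl aldehyde; the new carbinol centre forms unselectively and is erased in step 29.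

Step 3
Reactants: 4 (4R)-5-azido-4-methylpent-1-en-3-ol
Product: 5 (4R)-5-azido-3-(tert-butyldiphenylsilyloxy)-4-methylpent-1-ene
Conditions: t-BuPh2SiCl, imidazole, DMF, rt
Reagents that add atoms: tert-butyl(chloro)diphenylsilane, CC(C)(C)[Si](Cl)(c1ccccc1)c1ccccc1
Why: Standard silylation; the diphenyl silyl ether is chosen because it must survive the acid of step 23.

Step 4
Reactants: 5 (4R)-5-azido-3-(tert-butyldiphenylsilyloxy)-4-methylpent-1-ene
Product: 6 (2R)-3-(tert-butyldiphenylsilyloxy)-2-methylpent-4-en-1-amine
Conditions: PPh3, THF/H2O, 50 °C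
Reagents that add atoms: none
Why: Staudinger reduction; it leaves the alkene and the silyl ether untouched.

Step 5
Reactants: 7 triethyl phosphonoacetate; 8 tert-butyl bromoacetate
Product: 9 4-tert-butyl 1-ethyl 2-(diethoxyphosphoryl)butanedioate (racemic)
Conditions: NaH, THF, 0 °C to rt
Reagents that add atoms: none
Why: C-alkylation of the stabilised phosphonate anion with a reactive α-halo ester; an excess of 7 limits dialkylation.

Step 6
Reactants: 9 4-tert-butyl 1-ethyl 2-(diethoxyphosphoryl)butanedioate; 10 chloroacetaldehyde
Product: 11 4-tert-butyl 1-ethyl (E)-2-(2-chloroethylidene)butanedioate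
Conditions: LiCl, DBU, MeCN, 0 °C
Reagents that add atoms: none
Why: Horner–Wadsworth–Emmons olefination under Masamune–Roush conditions; the mild base spares the allylic chloride and the aldehyde substituent should end trans to the ethyl ester.

Step 7
Reactants: 11 4-tert-butyl 1-ethyl (E)-2-(2-chloroethylidene)butanedioate
Product: 12 tert-butyl (E)-5-chloro-3-(hydroxymethyl)pent-3-enoate
Conditions: i-Bu2AlH (2.2 equiv), CH2Cl2, −78 °C
Reagents that add atoms: none
Why: 1,2-Reduction of the conjugated ethyl ester; the tert-butyl ester reacts much more slowly at −78 °C, and the E geometry keeps the new hydroxyl away from the chloride.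

Step 8
Reactants: 12 tert-butyl (E)-5-chloro-3-(hydroxymethyl)pent-3-enoate; 13 methyl malonyl chloride
Product: 14 tert-butyl (E)-5-chloro-3-[(3-methoxy-3-oxopropanoyloxy)methyl]pent-3-enoate
Conditions: pyridine, CH2Cl2, 0 °C
Reagents that add atoms: none
Why: O-acylation of a primary allylic alcohol with an acid chloride; it tethers the malonate nucleophile through what becomes the lactone.

Step 9
Reactants: 14 tert-butyl (E)-5-chloro-3-[(3-methoxy-3-oxopropanoyloxy)methyl]pent-3-enoate
Product: 15 methyl (4S)-4-(2-tert-butoxy-2-oxoethyl)-2-oxo-4-vinyloxolane-3-carboxylate (C3 epimers)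
Conditions: Pd2(dba)3·CHCl3 (2.5 mol %), (S,S)-DACH-phenyl Trost ligand (7.5 mol %), Cs2CO3, CH2Cl2, 0 °C to rt
Reagents that add atoms: none
Why: Intramolecular palladium-catalysed asymmetric allylic alkylation; the malonate attacks the substituted allyl terminus in a 5-exo closure, forming C6–C18 with the vinyl group. The two allyl faces interconvert through the η1 complex at the CH2 terminus, so the ligand decides the C18 configuration.

Step 10
Reactants: 15 methyl (4S)-4-(2-tert-butoxy-2-oxoethyl)-2-oxo-4-vinyloxolane-3-carboxylate
Product: 16 2-[(3S)-4-(methoxycarbonyl)-5-oxo-3-vinyloxolan-3-yl]acetic acid (C4 epimers of the ring)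
Conditions: CF3CO2H, CH2Cl2, rt
Reagents that add atoms: none
Why: Acidolysis of the tert-butyl ester; the methyl ester, lactone and vinyl group are stable to it.

Step 11
Reactants: 16 2-[(3S)-4-(methoxycarbonyl)-5-oxo-3-vinyloxolan-3-yl]acetic acid; 6 (2R)-3-(tert-butyldiphenylsilyloxy)-2-methylpent-4-en-1-amine
Product: 17 2-[(3S)-4-{[(2R)-3-(tert-butyldiphenylsilyloxy)-2-methylpent-4-enyl]carbamoyl}-5-oxo-3-vinyloxolan-3-yl]acetic acid
Conditions: Et3N (1 equiv), toluene, 80 °C
Reagents that add atoms: none
Why: Aminolysis of the activated malonyl ester/lactone by the primary amine; whichever acyl group is attacked, relactonisation onto the other gives the same lactone amide with loss of methanol.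

Step 12
Reactants: 17 lactone amide acid
Product: 18 cis-fused γ-lactone glutarimide (6R,18S): N-substituted glutarimide with C6–H between imide C7=O and lactone C13=O, lactone oxygen on C19, vinyl on C18
Conditions: 1,1'-carbonyldiimidazole, THF, rt; then DBU, 40 °C
Reagents that add atoms: none
Why: Amic acid to imide closure through the acyl imidazolide; the acidic C6–H lets the ring fusion settle as the only unstrained, cis-fused isomer.

Step 13
Reactants: 18 cis-fused γ-lactone glutarimide; 19 dimethyl itaconate
Product: 20 Michael adduct (6R,18S; C4 epimers): lactone imide with the CH2CH(CO2Me)CH2CO2Me chain on C6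
Conditions: DBU (0.3 equiv), MeCN, 50 °C
Reagents that add atoms: none
Why: Michael addition of the β-dicarbonyl carbon C6; a 5/6 ring fusion can only be alkylated to the cis-fused product, so C5 ends cis to the vinyl group and the lactone carbonyl cis to C19, which sets C6.

Step 14
Reactants: 20 Michael adduct
Product: 21 lactol (6S,18S; epimers at C4 and the lactol carbon): as 20 with the lactone C=O reduced to CH(OH)
Conditions: LiN(i-Pr)2 (3.3 equiv), THF, −78 °C; then i-Bu2AlH (1.5 equiv), −78 to −40 °C; AcOH quench
Reagents that add atoms: none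
Why: Half-reduction of a lactone with i-Bu2AlH; the imide (C10 enolate) and both methyl esters (succinate bis-enolate) are shielded in situ as lithium enolates, so the non-enolisable lactone is the only free carbonyl.

Step 15
Reactants: 21 lactol
Product: 23 acetoxymethyl ethynyl glutarimide diester (6R,18S; C4 epimers), via hydroxymethyl ethynyl glutarimide 22 (not isolated)
Conditions: LiN(i-Pr)2 (4.5 equiv), Me3SiCHN2, THF, −78 to 0 °C; AcOH, −78 °C; then Ac2O, pyridine, DMAP, 0 °C
Reagents that add atoms: (trimethylsilyl)diazomethane, C[Si](C)(C)C=[N+]=[N-]; acetic anhydride, CC(=O)OC(C)=O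
Why: Colvin rearrangement of the aldehyde released from the lactolate (Peterson elimination, loss of N2, 1,2-hydride shift) gives the terminal alkyne. The imide stays shielded as its enolate, and the freed C19 hydroxyl is acetylated at once so that it cannot open the imide.

Step 16
Reactants: 23 acetoxymethyl ethynyl glutarimide diester
Product: 24 propargylic alcohol (C11–OH)
Conditions: Zn(OTf)2, Et3N, (CH2O)n, toluene, 60 °C
Reagents that add atoms: formaldehyde (from paraformaldehyde), C=O
Why: Addition of the zinc acetylide formed in situ to formaldehyde; only the alkyne C–H is metalated under these amine-base conditions, so imide, esters and acetate are untouched.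

Step 17
Reactants: 24 propargylic alcohol
Product: 25 propargylic tert-butyldimethylsilyl ether
Conditions: t-BuMe2SiCl, imidazole, CH2Cl2, rt
Reagents that add atoms: tert-butyl(chloro)dimethylsilane, CC(C)(C)[Si](C)(C)Cl
Why: Standard silylation; the ether is thermally stable in step 21 and ionises under the acid of step 23.

Step 18
Reactants: 25 propargylic silyl ether
Product: 26 succinic half-ester (free C17 acid, C3 methyl ester)
Conditions: Me3SnOH, ClCH2CH2Cl, 70 °C; dilute HCl work-up
Reagents that add atoms: trimethyltin hydroxide, C[Sn](C)(C)O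
Why: Trimethyltin hydroxide cleaves the less hindered CH2CO2Me ester in preference to the α-branched C3 ester and the neopentyl acetate.

Step 19
Reactants: 26 succinic half-ester
Product: 29 2-substituted 3-ethoxycyclobutanone (diastereomers), via acid chloride 27 (not isolated), via aldoketene 28 (not isolated)
Conditions: (COCl)2, cat. DMF, CH2Cl2, 0 °C; then ethyl vinyl ether (solvent), Et3N (slow addition), 35 °C
Reagents that add atoms: ethyl vinyl ether, C=COCC
Why: Dehydrochlorination gives the aldoketene, which undergoes thermal [2+2] cycloaddition with the electron-rich enol ether; the ketene carbonyl carbon bonds to the enol ether CH2, so OEt ends β to the ketone. The excess of vinyl ether outruns addition to the tethered alkyne.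

Step 20
Reactants: 29 2-substituted 3-ethoxycyclobutanone
Product: 30 cyclobutenone (6R,18S; C4 epimers): N-substituted glutarimide with C6 bearing C≡C–CH2OSiMe2t-Bu and CH2CH(CO2Me)(2-oxocyclobut-3-enyl, attached at its α-carbon), C18 bearing vinyl and CH2OAc
Conditions: DBU (1.1 equiv), CH2Cl2, −20 to 0 °C
Reagents that add atoms: none
Why: E1cB loss of ethanol from the β-alkoxy cyclobutanone gives the endocyclic enone; low temperature and short contact limit migration of the double bond toward C4.

Step 21
Reactants: 30 cyclobutenone
Product: 35 spiro-glutarimide hydroxyindane (6R,18S; C4 epimers), via vinylketene 31 (not isolated), via fused cyclobutenone 32 (not isolated), via dienylketene 33 (not isolated), via cyclohexadienone 34 (not isolated)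
Conditions: toluene (0.005 M, degassed), 110 °C, sealed tube; raise to 130 °C if needed
Reagents that add atoms: none
Why: Heating opens 30 by a 4π electrocyclic reaction to vinylketene 31. Its C17=C14 bond adds across the tethered alkyne in a [2+2] sense, forming C14–C13 and C17–C12 and closing ring A as the five-membered ring of bicyclo[3.2.0] cyclobutenone 32 (exo closure through the tether C4–C5–C6). A second 4π opening gives dienylketene 33, 6π electrocyclisation (C17–C16) closes ring B as cyclohexadienone 34, and tautomerisation gives phenol 35. The closest known reaction is the Danheiser benzannulation in its intramolecular form. No stereocentre is formed; C6, C18 and C23 are sp3 spectators and C4 is carried as a mixture. Regiochemistry is fixed by the tether, since the ketene α-carbon can only reach the proximal alkyne carbon, so OH ends para to C14 and the CH2O group at C12. The chemoselectivity needed is alkyne over the C18 vinyl group (four-atom tether, slower) and over dimerisation, which the short tether and high dilution should secure.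

Step 22
Reactants: 35 spiro-glutarimide hydroxyindane
Product: 36 C9 hydroxylactam (epimers at C9 and C4)
Conditions: LiBH(s-Bu)3 (2.5 equiv), THF, −78 °C; NH4Cl work-up
Reagents that add atoms: none
Why: Partial reduction of an imide by a bulky borohydride at the less hindered carbonyl; C7 is flanked by the spiro quaternary carbon C6, and esters and the acetate are not reduced at −78 °C.

Step 23
Reactants: 36 C9 hydroxylactam
Product: 38 bridged lactam phenol (6R,10S,18R; C4 epimers), via bridged aryl aminal 37 (not isolated)
Conditions: CF3CO2H (10 equiv), CH2Cl2, −20 to 0 °C; then Et3SiH (5 equiv), 0 °C to rt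
Reagents that add atoms: none
Why: Acid converts the hydroxylactam into the N-acyliminium ion/enamide and the benzylic silyl ether into an ortho-hydroxybenzyl cation. The enamide carbon C10 attacks C11 to close ring C, and C10 can only form with C11 syn to the aryl bridge. The new N-acyliminium ion, resting as aminal 37, is reduced by Et3SiH to the lactam CH2.

Step 24
Reactants: 38 bridged lactam phenol (C4 epimers)
Product: 39 bridged lactam phenol with (4R) configuration
Conditions: DBU (2 equiv), toluene, 80 °C
Reagents that add atoms: none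
Why: Base equilibration of the benzylic ester; in the rigid tetracycle the C7 acyl group is pseudo-axial on ring A, so the ester should prefer the opposite face, cis to C18, which is the (4R) epimer.

Step 25
Reactants: 39 bridged lactam phenol (4R)
Product: 40 diene allylic alcohol (free C22–OH)
Conditions: n-Bu4NF, AcOH, THF, rt
Reagents that add atoms: none
Why: Fluoride cleavage of the silyl ether, buffered so that the acetate and the C4 centre are not disturbed; the free allylic alcohol is the better metathesis partner.

Step 26
Reactants: 40 diene allylic alcohol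
Product: 41 pentacyclic phenol with C20=C21 alkene in ring E
Conditions: second-generation Grubbs catalyst (H2IMes)(PCy3)Cl2Ru=CHPh (15 mol %), CH2Cl2 (0.002 M), 40 °C
Reagents that add atoms: none
Why: Ring-closing metathesis; the catalyst loads on the allylic alcohol alkene and closes onto the C18 vinyl group, which the bicyclic core holds over ring D.

Step 27
Reactants: 41 pentacyclic phenol
Product: 42 para-quinol dienone (4R,6S,10S,14S,18R,23R)
Conditions: PhI(OAc)2, MeCN/H2O (4:1), 0 °C
Reagents that add atoms: water, O
Why: Oxidative dearomatisation of a para-alkyl phenol; water attacks C14 of the phenoxonium species on the face opposite the adjacent C4 ester, giving the (14S) carbinol.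

Step 28
Reactants: 42 para-quinol dienone
Product: 43 saturated ring E alcohol with the ring B enone
Conditions: H2 (1 atm), Pd/C, EtOAc, rt
Reagents that add atoms: none
Why: Heterogeneous hydrogenation reduces the two disubstituted alkenes (C15=C16 and C20=C21); the tetrasubstituted enone alkene C12=C13 is too hindered to react.

Step 29
Reactants: 43 saturated ring E alcohol
Product: 44 CNP0211170.1
Conditions: Dess–Martin periodinane, NaHCO3, CH2Cl2, 0 °C to rt
Reagents that add atoms: none
Why: Oxidation of the secondary C22 alcohol; the tertiary C14 alcohol cannot react and the buffered neutral medium protects the C23 methine and the β-hydroxy ester.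

Compound list

1 | methyl (R)-3-hydroxy-2-methylpropanoate | COC(=O)[C@H](C)CO | starting material
2 | methyl (R)-3-azido-2-methylpropanoate | COC(=O)[C@H](C)CN=[N+]=[N-] | intermediate
3 | (R)-3-azido-2-methylpropanal | O=C[C@H](C)CN=[N+]=[N-] | intermediate (not isolated)
4 | (4R)-5-azido-4-methylpent-1-en-3-ol, both C3 epimers | C=CC(O)[C@H](C)CN=[N+]=[N-] | intermediate
5 | (4R)-5-azido-3-(tert-butyldiphenylsilyloxy)-4-methylpent-1-ene | C=CC(O[Si](c1ccccc1)(c1ccccc1)C(C)(C)C)[C@H](C)CN=[N+]=[N-] | intermediate
6 | (2R)-3-(tert-butyldiphenylsilyloxy)-2-methylpent-4-en-1-amine | C=CC(O[Si](c1ccccc1)(c1ccccc1)C(C)(C)C)[C@H](C)CN | intermediate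
7 | triethyl phosphonoacetate | CCOC(=O)CP(=O)(OCC)OCC | starting material
8 | tert-butyl bromoacetate | CC(C)(C)OC(=O)CBr | starting material
9 | 4-tert-butyl 1-ethyl 2-(diethoxyphosphoryl)butanedioate (racemic) | CCOC(=O)C(CC(=O)OC(C)(C)C)P(=O)(OCC)OCC | intermediate
10 | chloroacetaldehyde | O=CCCl | starting material
11 | 4-tert-butyl 1-ethyl (E)-2-(2-chloroethylidene)butanedioate | CCOC(=O)/C(=C/CCl)CC(=O)OC(C)(C)C | intermediate
12 | tert-butyl (E)-5-chloro-3-(hydroxymethyl)pent-3-enoate | OC/C(=C/CCl)CC(=O)OC(C)(C)C | intermediate
13 | methyl malonyl chloride (methyl 3-chloro-3-oxopropanoate) | COC(=O)CC(Cl)=O | starting material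
14 | tert-butyl (E)-5-chloro-3-[(3-methoxy-3-oxopropanoyloxy)methyl]pent-3-enoate | COC(=O)CC(=O)OC/C(=C/CCl)CC(=O)OC(C)(C)C | intermediate
15 | methyl (4S)-4-(2-tert-butoxy-2-oxoethyl)-2-oxo-4-vinyloxolane-3-carboxylate, C3 epimers | COC(=O)C1C(=O)OC[C@]1(C=C)CC(=O)OC(C)(C)C | intermediate
16 | 2-[(3S)-4-(methoxycarbonyl)-5-oxo-3-vinyloxolan-3-yl]acetic acid | COC(=O)C1C(=O)OC[C@]1(C=C)CC(=O)O | intermediate
17 | 2-[(3S)-4-{[(2R)-3-(tert-butyldiphenylsilyloxy)-2-methylpent-4-enyl]carbamoyl}-5-oxo-3-vinyloxolan-3-yl]acetic acid | C=CC(O[Si](c2ccccc2)(c2ccccc2)C(C)(C)C)[C@H](C)CNC(=O)C1C(=O)OC[C@]1(C=C)CC(=O)O | intermediate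
18 | cis-fused γ-lactone glutarimide (6R,18S,23R): N-[(2R)-3-silyloxy-2-methylpent-4-enyl] imide, C6–H between C7=O and lactone C13=O, vinyl on C18 | [C@H]12C(=O)N(C[C@@H](C)C(O[Si](c3ccccc3)(c3ccccc3)C(C)(C)C)C=C)C(=O)C[C@@]1(C=C)COC2=O | intermediate
19 | dimethyl itaconate | C=C(CC(=O)OC)C(=O)OC | starting material
20 | Michael adduct (6R,18S; C4 epimers): lactone imide 18 carrying CH2CH(CO2Me)CH2CO2Me on C6 | COC(=O)CC(C(=O)OC)C[C@]12C(=O)N(C[C@@H](C)C(O[Si](c3ccccc3)(c3ccccc3)C(C)(C)C)C=C)C(=O)C[C@@]1(C=C)COC2=O | intermediate
21 | lactol (6S,18S; epimers at C4 and the lactol carbon) | COC(=O)CC(C(=O)OC)C[C@]12C(=O)N(C[C@@H](C)C(O[Si](c3ccccc3)(c3ccccc3)C(C)(C)C)C=C)C(=O)C[C@@]1(C=C)COC2O | intermediate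
22 | hydroxymethyl ethynyl glutarimide diester (6R,18S; C4 epimers) | COC(=O)CC(C(=O)OC)C[C@@]2(C(=O)N(C[C@@H](C)C(O[Si](c3ccccc3)(c3ccccc3)C(C)(C)C)C=C)C(=O)C[C@]2(CO)C=C)C#C | intermediate (not isolated)
23 | acetoxymethyl ethynyl glutarimide diester (6R,18S; C4 epimers) | COC(=O)CC(C(=O)OC)C[C@@]2(C(=O)N(C[C@@H](C)C(O[Si](c3ccccc3)(c3ccccc3)C(C)(C)C)C=C)C(=O)C[C@]2(COC(C)=O)C=C)C#C | intermediate
24 | propargylic alcohol: 23 with C≡C–CH2OH at C6 | COC(=O)CC(C(=O)OC)C[C@@]2(C(=O)N(C[C@@H](C)C(O[Si](c3ccccc3)(c3ccccc3)C(C)(C)C)C=C)C(=O)C[C@]2(COC(C)=O)C=C)C#CCO | intermediate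
25 | propargylic tert-butyldimethylsilyl ether of 24 | COC(=O)CC(C(=O)OC)C[C@@]2(C(=O)N(C[C@@H](C)C(O[Si](c3ccccc3)(c3ccccc3)C(C)(C)C)C=C)C(=O)C[C@]2(COC(C)=O)C=C)C#CCO[Si](C)(C)C(C)(C)C | intermediate
26 | succinic half-ester: 25 with CH2CO2H in place of CH2CO2Me (C17 acid) | OC(=O)CC(C(=O)OC)C[C@@]2(C(=O)N(C[C@@H](C)C(O[Si](c3ccccc3)(c3ccccc3)C(C)(C)C)C=C)C(=O)C[C@]2(COC(C)=O)C=C)C#CCO[Si](C)(C)C(C)(C)C | intermediate
27 | acid chloride of 26 | O=C(Cl)CC(C(=O)OC)C[C@@]2(C(=O)N(C[C@@H](C)C(O[Si](c3ccccc3)(c3ccccc3)C(C)(C)C)C=C)C(=O)C[C@]2(COC(C)=O)C=C)C#CCO[Si](C)(C)C(C)(C)C | intermediate (not isolated)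
28 | aldoketene O=C=CH–CH(CO2Me)–CH2–C6 | O=C=CC(C(=O)OC)C[C@@]2(C(=O)N(C[C@@H](C)C(O[Si](c3ccccc3)(c3ccccc3)C(C)(C)C)C=C)C(=O)C[C@]2(COC(C)=O)C=C)C#CCO[Si](C)(C)C(C)(C)C | intermediate (not isolated)
29 | 3-ethoxycyclobutanone substituted at C2 by the CH(CO2Me)CH2–C6 chain (diastereomers) | CCOC1CC(=O)C1C(C(=O)OC)C[C@@]2(C(=O)N(C[C@@H](C)C(O[Si](c3ccccc3)(c3ccccc3)C(C)(C)C)C=C)C(=O)C[C@]2(COC(C)=O)C=C)C#CCO[Si](C)(C)C(C)(C)C | intermediate
30 | cyclobutenone, key-step precursor (6R,18S,23R; C4 epimers) | COC(=O)C(C1=CCC1=O)C[C@@]2(C(=O)N(C[C@@H](C)C(O[Si](c3ccccc3)(c3ccccc3)C(C)(C)C)C=C)C(=O)C[C@]2(COC(C)=O)C=C)C#CCO[Si](C)(C)C(C)(C)C | intermediate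
31 | vinylketene from 4π opening of 30 | COC(=O)C(C(C=C)=C=O)C[C@@]2(C(=O)N(C[C@@H](C)C(O[Si](c3ccccc3)(c3ccccc3)C(C)(C)C)C=C)C(=O)C[C@]2(COC(C)=O)C=C)C#CCO[Si](C)(C)C(C)(C)C | intermediate (not isolated)
32 | bicyclo[3.2.0]heptenone (ring A fused to a 4-vinylcyclobutenone), spiro to the imide | COC(=O)C1C[C@@]4(C(=O)N(C[C@@H](C)C(O[Si](c3ccccc3)(c3ccccc3)C(C)(C)C)C=C)C(=O)C[C@]4(COC(C)=O)C=C)C2=C(CO[Si](C)(C)C(C)(C)C)C(=O)C12C=C | intermediate (not isolated)
33 | dienylketene from 4π opening of 32 | COC(=O)C1C[C@@]4(C(=O)N(C[C@@H](C)C(O[Si](c3ccccc3)(c3ccccc3)C(C)(C)C)C=C)C(=O)C[C@]4(COC(C)=O)C=C)C(C(CO[Si](C)(C)C(C)(C)C)=C=O)=C1C=C | intermediate (not isolated)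
34 | cyclohexa-2,4-dienone from 6π closure of 33 | COC(=O)C1C[C@@]4(C(=O)N(C[C@@H](C)C(O[Si](c3ccccc3)(c3ccccc3)C(C)(C)C)C=C)C(=O)C[C@]4(COC(C)=O)C=C)C2=C(CO[Si](C)(C)C(C)(C)C)C(=O)CC=C12 | intermediate (not isolated)
35 | spiro-glutarimide hydroxyindane, key-step product (6R,18S,23R; C4 epimers): rings A and B at the phenol level, OH at C17, CH2OSiMe2t-Bu at C12 | COC(=O)C1C[C@@]4(C(=O)N(C[C@@H](C)C(O[Si](c3ccccc3)(c3ccccc3)C(C)(C)C)C=C)C(=O)C[C@]4(COC(C)=O)C=C)c2c1ccc(O)c2CO[Si](C)(C)C(C)(C)C | intermediate
36 | C9 hydroxylactam of 35 (epimers at C9 and C4) | COC(=O)C1C[C@@]4(C(=O)N(C[C@@H](C)C(O[Si](c3ccccc3)(c3ccccc3)C(C)(C)C)C=C)C(O)C[C@]4(COC(C)=O)C=C)c2c1ccc(O)c2CO[Si](C)(C)C(C)(C)C | intermediate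
37 | bridged aryl aminal: ring C closed, phenol oxygen bonded to C9 | COC(=O)C1C[C@@]23C(=O)N(C[C@@H](C)C(O[Si](c6ccccc6)(c6ccccc6)C(C)(C)C)C=C)C7[C@@H](Cc5c2c1ccc5O7)[C@]3(COC(C)=O)C=C | intermediate (not isolated)
38 | bridged lactam phenol, rings A–D (6R,10S,18R,23R; C4 epimers) | COC(=O)C1C[C@@]23C(=O)N(C[C@@H](C)C(O[Si](c6ccccc6)(c6ccccc6)C(C)(C)C)C=C)C[C@@H](Cc5c2c1ccc5O)[C@]3(COC(C)=O)C=C | intermediate
39 | bridged lactam phenol (4R,6R,10S,18R,23R) | COC(=O)[C@@H]1C[C@@]23C(=O)N(C[C@@H](C)C(O[Si](c6ccccc6)(c6ccccc6)C(C)(C)C)C=C)C[C@@H](Cc5c2c1ccc5O)[C@]3(COC(C)=O)C=C | intermediate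
40 | diene allylic alcohol: 39 with free C22–OH | COC(=O)[C@@H]1C[C@@]23C(=O)N(C[C@@H](C)C(O)C=C)C[C@@H](Cc5c2c1ccc5O)[C@]3(COC(C)=O)C=C | intermediate
41 | pentacyclic phenol with C20=C21 alkene and C22–OH in ring E | COC(=O)[C@@H]1C[C@@]23C(=O)N4C[C@@H](Cc5c2c1ccc5O)[C@]3(COC(C)=O)C=CC(O)[C@H](C)C4 | intermediate
42 | para-quinol dienone (4R,6S,10S,14S,18R,23R) | COC(=O)[C@@H]1C[C@@]23C(=O)N4C[C@@H](CC5=C2[C@]1(O)C=CC5=O)[C@]3(COC(C)=O)C=CC(O)[C@H](C)C4 | intermediate
43 | C22 alcohol of the target (saturated ring E, ring B enone) | COC(=O)[C@@H]1C[C@@]23C(=O)N4C[C@@H](CC5=C2[C@]1(O)CCC5=O)[C@]3(COC(C)=O)CCC(O)[C@H](C)C4 | intermediate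
44 | CNP0211170.1 (4R,6S,10S,14S,18R,23R) | COC(=O)[C@@H]1C[C@@]23C(=O)N4C[C@@H](CC5=C2[C@]1(O)CCC5=O)[C@]3(COC(C)=O)CCC(=O)[C@H](C)C4 | target

Total step count: 29. Longest linear sequence: 25 steps (steps 5 to 29, from triethyl phosphonoacetate 7); the amine branch (steps 1 to 4) joins at step 11.

Least certain steps

Step 21 (key step). The vinylketene may be lost to dimerisation, to reclosure, or to the C18 vinyl group before the unactivated alkyne adds, and the cyclobutenone 30 may isomerise toward the conjugated alkylidene cyclobutanone on the way to it. Fallback: generate the same vinylketene without a cyclobutenone. Acid 26 is converted through acid chloride 27 by Stille acylation (n-Bu3SnCH=CH2, Pd(PPh3)4) into the vinyl ketone F1. Detrifluoroacetylative diazo transfer (LiN(SiMe3)2, CF3CO2CH2CF3; then MsN3, Et3N) gives the α-diazo enone F2. Irradiation at about 300 nm brings about a Wolff rearrangement with vinyl migration to vinylketene 31 at room temperature, and warming completes the cascade to phenol 35, where the route is rejoined.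

Step 9. Enantioselection may be eroded by incomplete face exchange of the allyl complex, by an uncatalysed SN2' closure, or by elimination to the dienoate followed by a racemic Michael closure. Fallback: resolution instead of asymmetric catalysis. Chloride 14 is cyclised with an achiral catalyst (Pd(PPh3)4) to the racemate, which contains the enantiomeric lactone F3. Acidolysis gives racemic acid, that is 16 together with its enantiomer F4. Crystallisation with 1-phenylethylamine of the required handedness separates the diastereomeric salt F5, from which 16 is liberated and the route rejoined.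

Step 14. Shielding by the enolates may be incomplete, so that hydride also reaches the imide carbonyl C9 or a methyl ester. Fallback: carry the two ester groups as carboxylates, which need no enolisation. Adduct 20 is hydrolysed with excess Me3SnOH to the diacid F6. LiN(i-Pr)2 (two carboxylates and the imide enolate) and i-Bu2AlH give the lactol diacid F7, and the Colvin rearrangement gives the hydroxy alkyne diacid F8. Me3SiCHN2 in methanol restores both methyl esters to give 22, which is acetylated to 23.

Step 23. The N-acyliminium ion or the benzylic cation may be quenched or reduced before the enamide carbon reaches C11, giving open-chain lactam or a methyl arene. Fallback: close ring C on the intact imide and reduce afterwards. Phenol 35 is treated with Me3SiOTf and Et3N, so that the imide silyl enol ether at C10 captures the benzylic cation in a Mukaiyama-type alkylation, giving the bridged imide F9. LiBH(s-Bu)3 reduces its C9 carbonyl to the bridged hydroxylactam F10, and Et3SiH with BF3·OEt2 gives lactam 38.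

Step 24. The equilibrium may be slow, because the phenoxide lowers the acidity of C4–H, or may favour the wrong epimer if the conformational argument fails. Fallback: kinetic instead of thermodynamic control. Lactam 38 is converted with KN(SiMe3)2 (2.2 equiv, −78 °C) into the phenoxide ester enolate and protonated with a hindered phenol; protonation from the more open face gives the epimer that equilibration disfavours, and whichever mode gives (4R) is used to reach 39. No new compound is involved.

Step 26. Both alkenes are hindered, so initiation may be slow and the catalyst may decompose or dimerise the allylic alcohol before the nine-membered ring closes. Fallback: change the alkene partner and the order of oxidation. Alcohol 40 is oxidised with MnO2 to the vinyl ketone F11, whose electron-poor alkene does not homodimerise, and ring closure gives the cyclic enone F12. PhI(OAc)2 in aqueous acetonitrile gives the quinol enone F13, and hydrogenation of its two disubstituted alkenes gives target 44 directly.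

Further compounds

F1 | step 21 | vinyl ketone from 26: CH2=CH–C(=O)–CH2–CH(CO2Me)–CH2–C6 | C=CC(=O)CC(C(=O)OC)C[C@@]2(C(=O)N(C[C@@H](C)C(O[Si](c3ccccc3)(c3ccccc3)C(C)(C)C)C=C)C(=O)C[C@]2(COC(C)=O)C=C)C#CCO[Si](C)(C)C(C)(C)C
F2 | step 21 | α-diazo enone: CH2=CH–C(=O)–C(=N2)–CH(CO2Me)–CH2–C6 | C=CC(=O)C(=[N+]=[N-])C(C(=O)OC)C[C@@]2(C(=O)N(C[C@@H](C)C(O[Si](c3ccccc3)(c3ccccc3)C(C)(C)C)C=C)C(=O)C[C@]2(COC(C)=O)C=C)C#CCO[Si](C)(C)C(C)(C)C
F3 | step 9 | methyl (4R)-4-(2-tert-butoxy-2-oxoethyl)-2-oxo-4-vinyloxolane-3-carboxylate (enantiomer of 15) | COC(=O)C1C(=O)OC[C@@]1(C=C)CC(=O)OC(C)(C)C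
F4 | step 9 | 2-[(3R)-4-(methoxycarbonyl)-5-oxo-3-vinyloxolan-3-yl]acetic acid (enantiomer of 16) | COC(=O)C1C(=O)OC[C@@]1(C=C)CC(=O)O
F5 | step 9 | 1-phenylethylammonium salt of 16 (amine drawn without its configuration) | COC(=O)C1C(=O)OC[C@]1(C=C)CC(=O)[O-].CC([NH3+])c1ccccc1
F6 | step 14 | diacid of 20 (both methyl esters hydrolysed) | OC(=O)CC(C(=O)O)C[C@]12C(=O)N(C[C@@H](C)C(O[Si](c3ccccc3)(c3ccccc3)C(C)(C)C)C=C)C(=O)C[C@@]1(C=C)COC2=O
F7 | step 14 | lactol diacid | OC(=O)CC(C(=O)O)C[C@]12C(=O)N(C[C@@H](C)C(O[Si](c3ccccc3)(c3ccccc3)C(C)(C)C)C=C)C(=O)C[C@@]1(C=C)COC2O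
F8 | step 14 | hydroxymethyl ethynyl glutarimide diacid | OC(=O)CC(C(=O)O)C[C@@]2(C(=O)N(C[C@@H](C)C(O[Si](c3ccccc3)(c3ccccc3)C(C)(C)C)C=C)C(=O)C[C@]2(CO)C=C)C#C
F9 | step 23 | bridged imide phenol (ring C closed, C9=O retained) | COC(=O)C1C[C@@]23C(=O)N(C[C@@H](C)C(O[Si](c6ccccc6)(c6ccccc6)C(C)(C)C)C=C)C(=O)[C@@H](Cc5c2c1ccc5O)[C@]3(COC(C)=O)C=C
F10 | step 23 | bridged C9 hydroxylactam phenol | COC(=O)C1C[C@@]23C(=O)N(C[C@@H](C)C(O[Si](c6ccccc6)(c6ccccc6)C(C)(C)C)C=C)C(O)[C@@H](Cc5c2c1ccc5O)[C@]3(COC(C)=O)C=C
F0 | step 24 | none | none
F11 | step 26 | vinyl ketone from 40 (C22 ketone, open ring E) | COC(=O)[C@@H]1C[C@@]23C(=O)N(C[C@@H](C)C(=O)C=C)C[C@@H](Cc5c2c1ccc5O)[C@]3(COC(C)=O)C=C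
F12 | step 26 | pentacyclic phenol with ring E enone | COC(=O)[C@@H]1C[C@@]23C(=O)N4C[C@@H](Cc5c2c1ccc5O)[C@]3(COC(C)=O)C=CC(=O)[C@H](C)C4
F13 | step 26 | para-quinol dienone with ring E enone | COC(=O)[C@@H]1C[C@@]23C(=O)N4C[C@@H](CC5=C2[C@]1(O)C=CC5=O)[C@]3(COC(C)=O)C=CC(=O)[C@H](C)C4
A1 | alternative 1 | triethylsilyl ether of the target | COC(=O)[C@@H]1C[C@@]23C(=O)N4C[C@@H](CC5=C2[C@]1(O[Si](CC)(CC)CC)CCC5=O)[C@]3(COC(C)=O)CCC(=O)[C@H](C)C4
A4 | alternative 1 | six-membered ring A α-diazo ketone | O=C1C(=[N+]=[N-])C[C@@]23C(=O)N4C[C@@H](CC5=C2[C@]1(O[Si](CC)(CC)CC)CCC5=O)[C@]3(COC(C)=O)CCC(=O)[C@H](C)C4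
A2 | alternative 2 | bridged enamide keto-lactam (rings D and E) | O=C1N2C=C[C@](CO[Si](C)(C)C(C)(C)C)(CCC(=O)[C@H](C)C2)C13CC=CC3
A5 | alternative 2 | indolizidinone vinyl carbinol | O=C1N2C[C@@H](C)C(O)(C=C)C2C=C(CO[Si](C)(C)C(C)(C)C)C13CC=CC3
A3 | alternative 3 | nine-membered keto-lactam fused to ring C | N1C[C@@H](C)C(=O)CC[C@@]2(COC(C)=O)[C@@H](CO[Si](C)(C)C(C)(C)C)CC3(OCCO3)C[C@@]2(CCC(=O)OC)C1=O
A6 | alternative 3 | seven-membered N-propyl imide | CCCN1C(=O)CC[C@@]2(COC(C)=O)[C@@H](CO[Si](C)(C)C(C)(C)C)CC3(OCCO3)C[C@@]2(CCC(=O)OC)C1=O
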